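**Retrosynthetic overview** (quinone numbered C1–C8a, ring A = benzene ring, ring B = quinone ring, side chain C1' (benzylic) to C13')

1. Last, the C7' acetate is put on and the diol acetal taken off; before that, ring B is cut at C3–C4, C1–C2 and C1–C8a into an aryl(methoxy)carbene Cr(CO)5 complex, propyne and one CO ligand (Dötz benzannulation, then oxidation with (NH4)2Ce(NO3)6).
2. Enabling feature: ring A carries the side chain at C7, para to C4a, so both ortho carbons of the 4-alkylphenyl carbene are equivalent candidates for C8a; in ring B, C3 is an unsubstituted CH and the methyl sits on C2 next to C1=O, the pattern a terminal alkyne delivers; the C1/C4 dione is the oxidised form of the 4-methoxy-1-naphthol that the annulation gives.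
3. The carbene complex comes from an aryl bromide, itself made by B-alkyl Suzuki coupling (C2'–C3') of the 9-BBN adduct of 4-bromostyrene with an (E)-vinyl iodide.
4. The vinyl iodide comes from a terminal alkyne (zirconium-catalysed methylalumination, iodination), made by opening a terminal epoxide with lithiated 1-(trimethylsilyl)propyne; both stereocentres come from geraniol by Sharpless epoxidation (tertiary carbinol) and Payne rearrangement/hydroxide opening (inversion at the secondary carbon, erythro diol).
5. Ring order: ring A is bought (4-bromostyrene); ring B is the only ring formed, in step 9.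

Key step: step 9

Remark: the C4 carbonyl oxygen is taken to come from water in the oxidation with (NH4)2Ce(NO3)6 (the 4-methoxy group leaves as methanol), and in the SMILES of chromium carbonyl complexes the CO ligands are written as separate [C-]#[O+] units.

**Route**

Step 1
Reactants: 1 geraniol
Product: 2 (2S,3S)-2,3-epoxygeraniol
Conditions: Ti(OiPr)4 (5 mol %), diethyl L-(+)-tartrate (6 mol %), t-BuOOH (2 equiv, anhydrous), 4 Å molecular sieves, CH2Cl2, −20 °C
Reagents that add atoms: tert-butyl hydroperoxide, CC(C)(C)OO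
Why: Sharpless asymmetric epoxidation, in which the tetravalent titanium tartrate catalyst binds the allylic hydroxyl so that only the 2,3-alkene reacts, and with diethyl L-(+)-tartrate oxygen is delivered to the face that gives the (2S,3S)-epoxide, which sets the configuration of the future tertiary carbinol carbon.

Step 2
Reactants: 2 (2S,3S)-2,3-epoxygeraniol
Product: 3 (2R,3S)-3,7-dimethyloct-6-ene-1,2,3-triol
Conditions: 0.5 M aq. NaOH, t-BuOH, 75 °C
Reagents that add atoms: water, O
Why: Payne rearrangement followed by hydroxide opening of the resulting terminal epoxide at its CH2 group (direct hydroxide attack at C2 gives the same triol, and attack at the tertiary C3 does not compete in base) inverts C2 and keeps the C3–O bond, so the trans-epoxide should give the erythro (2R,3S)-triol stereospecifically.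

Step 3
Reactants: 3 (2R,3S)-triol
Product: 5 (2S)-6-methyl-2-[(2R)-oxiran-2-yl]hept-5-en-2-ol, via primary tosylate 4 (not isolated)
Conditions: TsCl (1.05 equiv), Bu2SnO (2 mol %), Et3N, CH2Cl2, 0 °C; then K2CO3, MeOH, 0 °C
Reagents that add atoms: none
Why: Bu2SnO-catalysed sulfonylation is selective for the primary hydroxyl of the 1,2-diol unit and the secondary alkoxide then displaces the tosylate in an intramolecular Williamson (3-exo-tet) closure, which leaves both stereocentres untouched because no C–O bond at a stereocentre is broken.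

Step 4
Reactants: 5 terminal epoxide, 6 1-(trimethylsilyl)propyne
Product: 8 (5R,6S)-6,10-dimethylundec-9-en-1-yne-5,6-diol, via silylalkyne diol 7 (not isolated)
Conditions: 6 (3.3 equiv), n-BuLi (3.2 equiv), THF, −78 °C; add 5, −78 → 0 °C; then MeOH, K2CO3, rt
Reagents that add atoms: none
Why: SN2 opening of a monosubstituted epoxide at its CH2 terminus by lithiated 1-(trimethylsilyl)propyne (the first equivalent only deprotonates the tertiary hydroxyl, whose lithium alkoxide in cold THF should not undergo Payne rearrangement quickly, and the silyl group directs reaction to the propargylic terminus), followed by methanolysis of the C–Si bond with K2CO3, with no stereocentre involved.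

Step 5
Reactants: 8 alkyne diol
Product: 10 (1E,5R,6S)-1-iodo-2,6,10-trimethylundeca-1,9-diene-5,6-diol, via alkenylalane 9 (not isolated)
Conditions: AlMe3 (5 equiv), Cp2ZrCl2 (0.3 equiv), CH2Cl2, 0 °C → rt; then I2, THF, −30 → 0 °C; aq. NaHCO3/Na2S2O3 work-up
Reagents that add atoms: trimethylaluminium, C[Al](C)C; iodine, [I][I]
Why: Negishi zirconium-catalysed methylalumination adds CH3 and Al syn across the terminal alkyne with CH3 on the internal carbon (the diol is carried as its aluminium alkoxide, as with free alkynols such as pent-4-yn-1-ol) and iodinolysis of the C–Al bond with retention should give the (E)-vinyl iodide.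

Step 6
Reactants: 10 vinyl iodide diol
Product: 11 (4R,5S)-4-[(3E)-4-iodo-3-methylbut-3-en-1-yl]-2,2,5-trimethyl-5-(4-methylpent-3-en-1-yl)-1,3-dioxolane
Conditions: 2,2-dimethoxypropane, PPTS (5 mol %), CH2Cl2, rt
Reagents that add atoms: 2,2-dimethoxypropane, COC(C)(C)OC
Why: Acid-catalysed transketalisation of the 1,2-diol to the isopropylidene acetal, chosen because it withstands the borane, the aqueous base, t-BuLi and the alkylating agent of the next steps and leaves both stereocentres untouched.

Step 7
Reactants: 12 4-bromostyrene, 11 vinyl iodide acetonide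
Product: 14 (4R,5S)-4-[(3E)-6-(4-bromophenyl)-3-methylhex-3-en-1-yl]-2,2,5-trimethyl-5-(4-methylpent-3-en-1-yl)-1,3-dioxolane, via alkylborane 13 (not isolated)
Conditions: 12 (1.6 equiv), 9-BBN (1.5 equiv), THF, 0 °C → rt; then 11, PdCl2(dppf) (5 mol %), AsPh3 (5 mol %), Cs2CO3 (3 equiv), DMF/H2O, rt
Reagents that add atoms: none
Why: Anti-Markovnikov hydroboration of the styrene with 9-BBN and B-alkyl Suzuki–Miyaura coupling, in which oxidative addition of zerovalent palladium to the alkenyl C–I bond at room temperature should be much faster than to the aryl C–Br bond and proceeds with retention of the (E)-geometry.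

Step 8
Reactants: 14 aryl bromide, 15 hexacarbonylchromium Cr(CO)6
Product: 18 pentacarbonyl{methoxy[4-((3E)-4-methyl-6-((4R,5S)-2,2,5-trimethyl-5-(4-methylpent-3-en-1-yl)-1,3-dioxolan-4-yl)hex-3-en-1-yl)phenyl]methylidene}chromium, via aryllithium 16 (not isolated), via lithium acylchromate 17 (not isolated)
Conditions: t-BuLi (2.1 equiv), THF/Et2O, −78 °C; Cr(CO)6 (1.1 equiv), −78 → 0 °C; then Me3OBF4 (1.5 equiv), CH2Cl2/H2O, 0 °C
Reagents that add atoms: trimethyloxonium tetrafluoroborate, C[O+](C)C.F[B-](F)(F)F
Why: Fischer carbene synthesis, in which bromine–lithium exchange at −78 °C is faster than any deprotonation, the aryllithium adds to a CO ligand of Cr(CO)6 to give the acylchromate and O-methylation with Me3OBF4 gives the methoxycarbene complex, conditions that the acetal and the trisubstituted alkenes tolerate.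

Step 9
Reactants: 18 aryl(methoxy)carbene complex, 19 propyne
Product: 21 2-methyl-7-{(3E)-4-methyl-6-[(4R,5S)-2,2,5-trimethyl-5-(4-methylpent-3-en-1-yl)-1,3-dioxolan-4-yl]hex-3-en-1-yl}naphthalene-1,4-dione, via naphthol tricarbonylchromium complex 20 (not isolated)
Conditions: 19 (3 equiv, THF solution), degassed THF (0.05 M), 50 °C, sealed tube; then (NH4)2Ce(NO3)6 (7 equiv), MeCN/H2O, 0 °C
Reagents that add atoms: water, O
Why: Thermal loss of one CO from 18 lets propyne coordinate and insert into the Cr=C bond with its unsubstituted carbon bonding to the carbene carbon; CO insertion then gives a chromium-bound dienylketene, which closes onto an ortho carbon of the aryl ring and tautomerises to the 4-methoxy-1-naphthol complex 20, so that C3–C4, C1–C2 and C1–C8a are made from three components in one operation. The closest known reaction type is the Dötz benzannulation of aryl(methoxy)carbene pentacarbonylchromium complexes with terminal alkynes, followed by oxidative work-up with tetravalent cerium to the 1,4-naphthoquinone. Ring B is the only ring closed, by a 6π electrocyclic ring closure of the dienylketene (formal [3+2+1] assembly) in which the C1–C8a bond forms. No stereocentre is created, and the two dioxolane stereocentres and the (E)-alkene are remote and untouched. Three selectivities are needed: the regiochemistry of alkyne insertion (secured by the H versus CH3 difference of propyne, which puts the methyl on C2 next to the CO-derived C1), the site of ring closure (secured by the para substitution of ring A, whose two ortho carbons are equivalent, so only the 7-substituted naphthalene can form) and chemoselectivity for the alkyne over the two trisubstituted alkenes (which do not insert into aryl carbene complexes under these conditions). Oxidation of 20 with (NH4)2Ce(NO3)6 then removes chromium and converts the 4-methoxy-1-naphthol directly into the quinone with loss of methanol.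

Step 10
Reactants: 21 quinone acetonide
Product: 22 7-[(3E,7R,8S)-7,8-dihydroxy-4,8,12-trimethyltrideca-3,11-dien-1-yl]-2-methylnaphthalene-1,4-dione
Conditions: AcOH/THF/H2O (3:1:1), 45 °C
Reagents that add atoms: none
Why: Acid-catalysed hydrolysis of the isopropylidene acetal in mild aqueous acetic acid, which the quinone and the trisubstituted alkenes should tolerate and which converts any acetal already opened in step 9 into the same diol, with no C–O bond at a stereocentre broken.

Step 11
Reactants: 22 quinone diol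
Product: 23 chabrolonaphthoquinone B, (3E,7R,8S)-8-hydroxy-4,8,12-trimethyl-1-(7-methyl-5,8-dioxo-5,8-dihydronaphthalen-2-yl)trideca-3,11-dien-7-yl acetate
Conditions: Ac2O (1.5 equiv), pyridine, DMAP (5 mol %), CH2Cl2, 0 °C → rt
Reagents that add atoms: acetic anhydride, CC(=O)OC(C)=O
Why: DMAP-catalysed acylation distinguishes the secondary from the tertiary hydroxyl on steric grounds, so only the C7' hydroxyl should be acetylated and no stereocentre is affected.

**Compound list**

1 | geraniol, (2E)-3,7-dimethylocta-2,6-dien-1-ol | CC(C)=CCC/C(C)=C/CO | starting material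
2 | (2S,3S)-2,3-epoxygeraniol, [(2S,3S)-3-methyl-3-(4-methylpent-3-en-1-yl)oxiran-2-yl]methanol | OC[C@@H]1O[C@@]1(C)CCC=C(C)C | intermediate
3 | (2R,3S)-3,7-dimethyloct-6-ene-1,2,3-triol | O[C@H](CO)[C@@](C)(O)CCC=C(C)C | intermediate
4 | (2R,3S)-2,3-dihydroxy-3,7-dimethyloct-6-en-1-yl 4-methylbenzenesulfonate | O[C@H](COS(=O)(=O)c1ccc(C)cc1)[C@@](C)(O)CCC=C(C)C | intermediate
5 | (2S)-6-methyl-2-[(2R)-oxiran-2-yl]hept-5-en-2-ol | C1O[C@H]1[C@@](C)(O)CCC=C(C)C | intermediate
6 | 1-(trimethylsilyl)propyne, trimethyl(prop-1-yn-1-yl)silane | CC#C[Si](C)(C)C | starting material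
7 | (5R,6S)-6,10-dimethyl-1-(trimethylsilyl)undec-9-en-1-yne-5,6-diol | O[C@H](CCC#C[Si](C)(C)C)[C@@](C)(O)CCC=C(C)C | intermediate
8 | (5R,6S)-6,10-dimethylundec-9-en-1-yne-5,6-diol | O[C@H](CCC#C)[C@@](C)(O)CCC=C(C)C | intermediate
9 | (E)-alkenyl(dimethyl)alane from 8, diol held as cyclic methylaluminium dialkoxide, carbinol configurations as in 8 | C[Al]1O[C@H](CC/C(C)=C/[Al](C)C)[C@@](C)(O1)CCC=C(C)C | intermediate
10 | (1E,5R,6S)-1-iodo-2,6,10-trimethylundeca-1,9-diene-5,6-diol | O[C@H](CC/C(C)=C/I)[C@@](C)(O)CCC=C(C)C | intermediate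
11 | (4R,5S)-4-[(3E)-4-iodo-3-methylbut-3-en-1-yl]-2,2,5-trimethyl-5-(4-methylpent-3-en-1-yl)-1,3-dioxolane | CC1(C)O[C@H](CC/C(C)=C/I)[C@@](C)(O1)CCC=C(C)C | intermediate
12 | 4-bromostyrene, 1-bromo-4-ethenylbenzene | C=Cc1ccc(Br)cc1 | starting material
13 | 9-[2-(4-bromophenyl)ethyl]-9-borabicyclo[3.3.1]nonane | Brc1ccc(CCB2C3CCCC2CCC3)cc1 | intermediate
14 | (4R,5S)-4-[(3E)-6-(4-bromophenyl)-3-methylhex-3-en-1-yl]-2,2,5-trimethyl-5-(4-methylpent-3-en-1-yl)-1,3-dioxolane | CC1(C)O[C@H](CC/C(C)=C/CCc2ccc(Br)cc2)[C@@](C)(O1)CCC=C(C)C | intermediate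
15 | hexacarbonylchromium Cr(CO)6 | [Cr].[C-]#[O+].[C-]#[O+].[C-]#[O+].[C-]#[O+].[C-]#[O+].[C-]#[O+] | starting material
16 | aryllithium from 14 (Li in place of Br) | CC1(C)O[C@H](CC/C(C)=C/CCc2ccc([Li])cc2)[C@@](C)(O1)CCC=C(C)C | intermediate
17 | lithium pentacarbonyl(aroyl)chromate from 16 and Cr(CO)6 | [Li+].CC1(C)O[C@H](CC/C(C)=C/CCc2ccc(cc2)C([O-])=[Cr])[C@@](C)(O1)CCC=C(C)C.[C-]#[O+].[C-]#[O+].[C-]#[O+].[C-]#[O+].[C-]#[O+] | intermediate
18 | pentacarbonyl{methoxy[4-((3E)-4-methyl-6-((4R,5S)-2,2,5-trimethyl-5-(4-methylpent-3-en-1-yl)-1,3-dioxolan-4-yl)hex-3-en-1-yl)phenyl]methylidene}chromium | CC1(C)O[C@H](CC/C(C)=C/CCc2ccc(cc2)C(OC)=[Cr])[C@@](C)(O1)CCC=C(C)C.[C-]#[O+].[C-]#[O+].[C-]#[O+].[C-]#[O+].[C-]#[O+] | intermediate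
19 | propyne | CC#C | starting material
20 | tricarbonyl(η6-arene)chromium complex of 4-methoxy-2-methyl-7-{(3E)-4-methyl-6-[(4R,5S)-2,2,5-trimethyl-5-(4-methylpent-3-en-1-yl)-1,3-dioxolan-4-yl]hex-3-en-1-yl}naphthalen-1-ol | CC1(C)O[C@H](CC/C(C)=C/CCc2ccc3c(OC)cc(C)c(O)c3c2)[C@@](C)(O1)CCC=C(C)C.[Cr].[C-]#[O+].[C-]#[O+].[C-]#[O+] | intermediate
21 | 2-methyl-7-{(3E)-4-methyl-6-[(4R,5S)-2,2,5-trimethyl-5-(4-methylpent-3-en-1-yl)-1,3-dioxolan-4-yl]hex-3-en-1-yl}naphthalene-1,4-dione | CC1(C)O[C@H](CC/C(C)=C/CCc2ccc3c(c2)C(=O)C(C)=CC3=O)[C@@](C)(O1)CCC=C(C)C | intermediate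
22 | 7-[(3E,7R,8S)-7,8-dihydroxy-4,8,12-trimethyltrideca-3,11-dien-1-yl]-2-methylnaphthalene-1,4-dione | O[C@H](CC/C(C)=C/CCc1ccc2c(c1)C(=O)C(C)=CC2=O)[C@@](C)(O)CCC=C(C)C | intermediate
23 | chabrolonaphthoquinone B, (3E,7R,8S)-8-hydroxy-4,8,12-trimethyl-1-(7-methyl-5,8-dioxo-5,8-dihydronaphthalen-2-yl)trideca-3,11-dien-7-yl acetate | CC(=O)O[C@H](CC/C(C)=C/CCc1ccc2c(c1)C(=O)C(C)=CC2=O)[C@@](C)(O)CCC=C(C)C | target

**Step count and risks**

Total step count: 11. Longest linear sequence: 11 steps (geraniol 1 to 23); compounds 6, 12, 15 and 19 are bought.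

Steps most likely to fail:

Step 9. After alkyne insertion the vinylcarbene may take up a second propyne, or collapse to cyclobutenone, furan or indene products faster than CO insertion and electrocyclisation, and the volatile alkyne may leave the solution, so that conversion to the naphthol stays low. The fallback sets out from 14 and comes back to the route at 21, building ring B by directed ortho metalation and anionic cyclisation. Bromine–lithium exchange of 14 (t-BuLi, THF, −78 °C) and trapping of 16 with N,N-diethylcarbamoyl chloride should give the N,N-diethylbenzamide F1. Directed ortho metalation (s-BuLi, TMEDA, THF, −78 °C) should give the ortho-lithiated amide F2, and allylation with 3-bromo-2-methylpropene under CuBr·SMe2 catalysis should give the 2-(2-methylallyl)benzamide F3. LiN(iPr)2 (THF, −78 °C → rt) should deprotonate the benzylic, allylic CH2; the allyl anion should attack the amide carbonyl through its terminus, expel diethylamide and aromatise to the 3-methyl-1-naphthol F4. Para-selective oxidation of F4 with (KSO3)2NO in buffered aqueous acetone should then give 21.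

Step 8. Bromine–lithium exchange may be incomplete, or the aryllithium may be quenched by protons before it adds to Cr(CO)6, so that the acylchromate never builds up. The fallback sets out from 14 and comes back at 18, reversing the polarity of carbene assembly. Hydroxycarbonylation of 14 (Pd(OAc)2, Xantphos, CO 1 atm, H2O, Et3N, DMF, 80 °C) should give the benzoic acid F5. Neutral chlorination with 1-chloro-N,N,2-trimethylprop-1-en-1-amine (CH2Cl2, 0 °C) should give the acid chloride F6. Addition of F6 to the dianion K2Cr(CO)5 F7 (made from Cr(CO)6 and C8K in THF at −78 °C) should give the potassium acylchromate F8, and O-methylation with Me3OBF4 should give 18.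

Step 7. Zerovalent palladium may insert into the aryl C–Br bond of 13 or 14 as well as into the C–I bond of 11, which would lead to oligomers and debrominated material. The fallback sets out from 11 and comes back at 14, moving the halogen discrimination to an aryl iodide against an aryl bromide. Coupling of 11 with vinylboronic acid pinacol ester (PdCl2(dppf), Cs2CO3, THF/H2O, rt) should give the (E)-1,3-diene F9. Hydroboration of its terminal vinyl group with 9-BBN should give the homoallylic borane F10, and coupling of F10 with 1-bromo-4-iodobenzene at room temperature (PdCl2(dppf), AsPh3, Cs2CO3, DMF/H2O), selective for C–I, should give 14.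

**Further compounds**

F1 | step 9 | N,N-diethyl-4-{(3E)-4-methyl-6-[(4R,5S)-2,2,5-trimethyl-5-(4-methylpent-3-en-1-yl)-1,3-dioxolan-4-yl]hex-3-en-1-yl}benzamide | CC1(C)O[C@H](CC/C(C)=C/CCc2ccc(cc2)C(=O)N(CC)CC)[C@@](C)(O1)CCC=C(C)C
F2 | step 9 | ortho-lithiated derivative of F1 (Li on the ring carbon next to the amide) | CC1(C)O[C@H](CC/C(C)=C/CCc2ccc(C(=O)N(CC)CC)c([Li])c2)[C@@](C)(O1)CCC=C(C)C
F3 | step 9 | N,N-diethyl-2-(2-methylprop-2-en-1-yl)-4-{(3E)-4-methyl-6-[(4R,5S)-2,2,5-trimethyl-5-(4-methylpent-3-en-1-yl)-1,3-dioxolan-4-yl]hex-3-en-1-yl}benzamide | CC1(C)O[C@H](CC/C(C)=C/CCc2ccc(C(=O)N(CC)CC)c(CC(C)=C)c2)[C@@](C)(O1)CCC=C(C)C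
F4 | step 9 | 3-methyl-6-{(3E)-4-methyl-6-[(4R,5S)-2,2,5-trimethyl-5-(4-methylpent-3-en-1-yl)-1,3-dioxolan-4-yl]hex-3-en-1-yl}naphthalen-1-ol | CC1(C)O[C@H](CC/C(C)=C/CCc2ccc3c(O)cc(C)cc3c2)[C@@](C)(O1)CCC=C(C)C
F5 | step 8 | 4-{(3E)-4-methyl-6-[(4R,5S)-2,2,5-trimethyl-5-(4-methylpent-3-en-1-yl)-1,3-dioxolan-4-yl]hex-3-en-1-yl}benzoic acid | CC1(C)O[C@H](CC/C(C)=C/CCc2ccc(cc2)C(O)=O)[C@@](C)(O1)CCC=C(C)C
F6 | step 8 | 4-{(3E)-4-methyl-6-[(4R,5S)-2,2,5-trimethyl-5-(4-methylpent-3-en-1-yl)-1,3-dioxolan-4-yl]hex-3-en-1-yl}benzoyl chloride | CC1(C)O[C@H](CC/C(C)=C/CCc2ccc(cc2)C(Cl)=O)[C@@](C)(O1)CCC=C(C)C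
F7 | step 8 | dipotassium pentacarbonylchromate K2Cr(CO)5 | [K+].[K+].[Cr-2].[C-]#[O+].[C-]#[O+].[C-]#[O+].[C-]#[O+].[C-]#[O+]
F8 | step 8 | potassium pentacarbonyl(aroyl)chromate (potassium analogue of 17) | [K+].CC1(C)O[C@H](CC/C(C)=C/CCc2ccc(cc2)C([O-])=[Cr])[C@@](C)(O1)CCC=C(C)C.[C-]#[O+].[C-]#[O+].[C-]#[O+].[C-]#[O+].[C-]#[O+]
F9 | step 7 | (4R,5S)-2,2,5-trimethyl-4-[(3E)-3-methylhexa-3,5-dien-1-yl]-5-(4-methylpent-3-en-1-yl)-1,3-dioxolane | CC1(C)O[C@H](CC/C(C)=C/C=C)[C@@](C)(O1)CCC=C(C)C
F10 | step 7 | 9-{(3E)-4-methyl-6-[(4R,5S)-2,2,5-trimethyl-5-(4-methylpent-3-en-1-yl)-1,3-dioxolan-4-yl]hex-3-en-1-yl}-9-borabicyclo[3.3.1]nonane | CC1(C)O[C@H](CC/C(C)=C/CCB2C3CCCC2CCC3)[C@@](C)(O1)CCC=C(C)C
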